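**Retrosynthetic overview**
1. The 15-membered lactone is closed last, at C1(=O)–O–C21. The 15Z alkene comes from syn semihydrogenation of a C15≡C16 alkyne. The C17 carbinol comes from reagent-controlled reduction of an enynone made by joining a C1–C16 tricyclic alkyne with a C17–C21 (E)-β-chloroenal.
2. Dehydropiperidine ring: C2=C3 comes from reduction and elimination of a cyclic β-keto ester, and N–C23–C2 from a Mannich closure with formaldehyde. The key C2–C3 bond comes from an intermolecular crossed Claisen condensation of tert-butyl acetate enolate with the spiropiperidine acetate.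
3. Piperidine ring: N–C5 comes from an intramolecular aza-Michael addition to an enoate. The enoate is installed on a C9 allyl group by hydroboration and B-alkyl Suzuki coupling.
4. C9, C13 and C14 are set on an (R)-phenylglycinol Meyers lactam of 2-oxocyclopentaneacetic acid (allylation at C9, convex-face methylation at C14). The lactam is then opened.
5. Ring order: cyclopentane (bought) → temporary γ-lactam → piperidine → dehydropiperidine → macrolactone. The chloroenal comes from 3-butyn-1-ol by syn stannylcupration and CuCl2 chlorodestannylation.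

**Assumption:** the SMILES is taken literally, i.e. 5R,9S,13R,14S,17R with a 15Z alkene and an 18E chloroalkene (Cl trans to C17, C17 cis to C20). Atom labels follow halichlorine numbering: C1 ester C=O, C2=C3, C4, C5 N–CH, C6–C8, C9 spiro, C10–C12, C13, C14 CHMe, C15=C16, C17 CHOH, C18=C19(Cl), C20, C21 OCH2, C23 NCH2.

**Step 1**
Reactants: 1 ethyl 2-(2-oxocyclopentyl)acetate (racemic)
Product: 2 2-(2-oxocyclopentyl)acetic acid (racemic)
Conditions: NaOH, EtOH/H2O, rt; then aq HCl
Reagents that add atoms: sodium hydroxide [Na+].[OH-]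
Why: Saponification of an unhindered ethyl ester is routine, and the racemic, enolisable centre (C13) is corrected in step 2.

**Step 2**
Reactants: 2 2-(2-oxocyclopentyl)acetic acid; 3 (R)-2-phenylglycinol
Product: 4 tricyclic Meyers lactam (9S,13R; phenyl-bearing carbon R)
Conditions: toluene, reflux, Dean–Stark, 18 h
Reagents that add atoms: none
Why: In this Meyers cyclodehydration to an N,O-acetal lactam, C13 epimerises through the enamine at reflux, so both enantiomers of 2 funnel into the one tricycle that has a cis-fused carbocycle/lactam pair and the angular C9–C10 bond cis to phenyl, which fixes 9S and 13R.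

**Step 3**
Reactants: 4 tricyclic Meyers lactam
Product: 5 (3aR,6aS)-6a-allyl-1-[(R)-2-hydroxy-1-phenylethyl]hexahydrocyclopenta[b]pyrrol-2(1H)-one
Conditions: allylSiMe3 (3 equiv), TiCl4 (2 equiv), CH2Cl2, −78 °C to rt
Reagents that add atoms: allyltrimethylsilane C=CC[Si](C)(C)C
Why: In this aza-Sakurai allylation of the N-acyliminium ion opened by TiCl4, the nucleophile can only add cis to H-13 because the bicyclo[3.3.0] lactam must stay cis-fused, so C–O is replaced by C–C with retention and quaternary C9 is set as S.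

**Step 4**
Reactants: 5 N-(hydroxyphenylethyl) allyl lactam
Product: 6 (3aR,6aS)-6a-allylhexahydrocyclopenta[b]pyrrol-2(1H)-one
Conditions: Na, NH3(l)/THF/EtOH, −78 °C
Reagents that add atoms: none
Why: Dissolving-metal cleavage of the benzylic C–N bond removes the auxiliary, while the isolated alkene, the lactam and both stereocentres are untouched at −78 °C.

**Step 5**
Reactants: 6 NH lactam
Product: 7 tert-butyl (3aR,6aS)-6a-allyl-2-oxohexahydrocyclopenta[b]pyrrole-1(2H)-carboxylate
Conditions: Boc2O, DMAP, THF, rt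
Reagents that add atoms: di-tert-butyl dicarbonate CC(C)(C)OC(=O)OC(=O)OC(C)(C)C
Why: DMAP-catalysed N-acylation gives the imide-type lactam, which eases enolisation at C14 and later directs hydroxide to the ring carbonyl.

**Step 6**
Reactants: 7 N-Boc lactam
Product: 9 tert-butyl (3R,3aR,6aS)-6a-allyl-3-methyl-2-oxohexahydrocyclopenta[b]pyrrole-1(2H)-carboxylate, via lithium lactam enolate 8 (not isolated)
Conditions: LiN(SiMe3)2, THF, −40 °C; MeI, −78 to 0 °C
Reagents that add atoms: iodomethane IC; LiN(SiMe3)2 [Li]N([Si](C)(C)C)[Si](C)(C)C (lithium stays only in 8)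
Why: In this enolate alkylation of a cup-shaped cis-bicyclo[3.3.0] system, MeI attacks the convex face, anti to C12 and cis to H-13 and the allyl group, which sets C14 in the spatial arrangement of the target.

**Step 7**
Reactants: 9 methylated N-Boc lactam
Product: 10 (2R)-2-[(1R,2S)-2-allyl-2-(Boc-amino)cyclopentyl]propanoic acid
Conditions: LiOH, THF/H2O, rt; then cold aq HCl to pH 3–4
Reagents that add atoms: lithium hydroxide [Li+].[OH-]
Why: In this imide-type hydrolysis, hydroxide attacks the more electrophilic ring carbonyl and the resulting carboxylate no longer enolises, so C14 is retained.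

**Step 8**
Reactants: 10 N-Boc amino acid
Product: 12 tert-butyl N-{(1S,2R)-1-allyl-2-[(R)-1-hydroxypropan-2-yl]cyclopentyl}carbamate, via mixed carbonic anhydride 11 (not isolated)
Conditions: ClCO2Et, Et3N, THF, 0 °C; then NaBH4, MeOH, 0 °C
Reagents that add atoms: ethyl chloroformate CCOC(=O)Cl (atoms stay only in 11)
Why: Mixed-anhydride activation followed by borohydride reduction takes the acid to the alcohol without touching the alkene (which a borane would attack) or the carbamate.

**Step 9**
Reactants: 12 primary alcohol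
Product: 13 TBDPS ether of 12
Conditions: TBDPSCl, imidazole, DMF, rt
Reagents that add atoms: tert-butylchlorodiphenylsilane CC(C)(C)[Si](Cl)(c1ccccc1)c1ccccc1
Why: Silylation of the only free hydroxyl gives an ether that survives the acid, the strong base and the borohydride used in steps 12–16.

**Step 10**
Reactants: 14 methyl propiolate
Product: 15 methyl (Z)-3-iodoacrylate
Conditions: NaI, AcOH, 70 °C
Reagents that add atoms: sodium iodide [Na+].[I-]
Why: Conjugate hydroiodination of an ynoate is a net anti addition of HI and gives the Z-iodoacrylate under kinetic control.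

**Step 11**
Reactants: 13 allyl carbamate; 15 methyl (Z)-3-iodoacrylate
Product: 17 methyl (Z)-6-{(1S,2R)-1-(Boc-amino)-2-[(R)-1-(TBDPS-oxy)propan-2-yl]cyclopentyl}hex-2-enoate, via B-alkyl-9-BBN borane 16 (not isolated)
Conditions: 9-BBN, THF, rt; then 15, PdCl2(dppf) (5 mol %), AsPh3, Cs2CO3, DMF/H2O, rt
Reagents that add atoms: 9-borabicyclo[3.3.1]nonane B1C2CCCC1CCC2 (boron unit stays only in 16)
Why: Anti-Markovnikov hydroboration of the only alkene followed by B-alkyl Suzuki–Miyaura coupling forms C5–C6 under mild basic conditions that spare the carbamate, the silyl ether and the ester.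

**Step 12**
Reactants: 17 N-Boc amino enoate
Product: 19 methyl 2-{(1R,5S,7R)-1-[(R)-1-(TBDPS-oxy)propan-2-yl]-6-azaspiro[4.5]decan-7-yl}acetate, via free amino enoate 18 (not isolated)
Conditions: CF3CO2H, CH2Cl2, 0 °C to rt; concentrate; K2CO3, H2O/CH2Cl2, rt
Reagents that add atoms: none
Why: After Boc acidolysis, the intramolecular aza-Michael addition proceeds through a chair in which the C4 side chain and the more substituted C13 are both equatorial and C10 is axial, which places C4 cis to C13 on the new piperidine and sets 5R.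

**Step 13**
Reactants: 19 spiropiperidine methyl ester; 20 tert-butyl acetate
Product: 22 tert-butyl β-keto ester (5R,9S,13R,14R) with the chain C5–CH2–CO–CH2–CO2tBu, via lithium enolate of tert-butyl acetate 21 (not isolated)
Conditions: 20 (4 equiv), LiN(SiMe3)2 (4.5 equiv), THF, −78 °C; add 19, −50 °C to rt; aq NH4Cl
Reagents that add atoms: LiN(SiMe3)2 [Li]N([Si](C)(C)C)[Si](C)(C)C (lithium stays only in 21)
Why: In this intermolecular crossed Claisen condensation, the hindered tert-butyl ester enolate self-condenses slowly, the methyl ester of 19 is the only good acyl acceptor, and deprotonation of the β-keto ester by excess base drives formation of the C2–C3 bond without disturbing C5 or the free NH.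

**Step 14**
Reactants: 22 amino β-keto ester
Product: 24 tert-butyl 3-oxo spiroquinolizidine-2-carboxylate (C2 epimers and enol), via N-hydroxymethyl hemiaminal 23 (not isolated)
Conditions: 37 % aq CH2O, EtOH, rt
Reagents that add atoms: formaldehyde C=O
Why: In this Mannich reaction, the secondary amine and formaldehyde give an iminium ion that is trapped by the doubly activated C2 to close the six-membered ring, and the labile C2 centre is erased in step 16.

**Step 15**
Reactants: 24 cyclic β-keto ester
Product: 25 cyclic β-hydroxy ester (mixture at C2 and C3)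
Conditions: NaBH4, MeOH, −20 to 0 °C
Reagents that add atoms: none
Why: Borohydride reduces only the ketone, and the C2/C3 diastereomer ratio is irrelevant because both carbons become sp2 in the next step.

**Step 16**
Reactants: 25 β-hydroxy ester
Product: 27 tert-butyl enoate of the spiroquinolizidine (C2=C3; 5R,9S,13R,14R) with C15 OTBDPS, via C3 mesylate 26 (not isolated)
Conditions: MsCl, Et3N, CH2Cl2, 0 °C; then DBU, rt
Reagents that add atoms: methanesulfonyl chloride CS(=O)(=O)Cl (atoms stay only in 26)
Why: Mesylation followed by E1cB elimination through the ester enolate converts every diastereomer into the conjugated 1,2,5,6-tetrahydropyridine-3-carboxylate, as in the classical arecoline-type dehydration.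

**Step 17**
Reactants: 27 TBDPS ether
Product: 28 C15 primary alcohol
Conditions: HF·pyridine, pyridine, THF, 0 °C to rt
Reagents that add atoms: none
Why: Buffered fluoride desilylation cleaves the Si–O bond while the tert-butyl enoate and the tertiary amine are inert.

**Step 18**
Reactants: 28 primary alcohol
Product: 29 C15 aldehyde (14R)
Conditions: nPr4N[RuO4] (5 mol %), NMO, 4 Å sieves, CH2Cl2, rt
Reagents that add atoms: none
Why: The Ley–Griffith oxidation is neutral, stops at the aldehyde and does not epimerise C14, and the aldehyde is used at once.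

**Step 19**
Reactants: 29 aldehyde
Product: 30 tricyclic terminal alkyne (C1–C16; 5R,9S,13R,14R)
Conditions: dimethyl (1-diazo-2-oxopropyl)phosphonate, K2CO3, MeOH, 0 °C to rt
Reagents that add atoms: dimethyl (1-diazo-2-oxopropyl)phosphonate CC(=O)C(=[N+]=[N-])P(=O)(OC)OC
Why: The Seyferth–Gilbert homologation in its Ohira–Bestmann form adds C16 under weakly basic conditions that leave α-branched aldehydes configurationally intact and do not attack the tert-butyl ester.

**Step 20**
Reactants: 31 3-butyn-1-ol
Product: 32 4-(TBS-oxy)but-1-yne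
Conditions: TBSCl, imidazole, CH2Cl2, rt
Reagents that add atoms: tert-butylchlorodimethylsilane CC(C)(C)[Si](C)(C)Cl
Why: This is a standard silylation of a primary alcohol.

**Step 21**
Reactants: 32 silyl ether alkyne
Product: 34 methyl 5-(TBS-oxy)pent-2-ynoate, via lithium acetylide 33 (not isolated)
Conditions: n-BuLi, THF, −78 °C; ClCO2Me, −78 to 0 °C
Reagents that add atoms: methyl chloroformate COC(=O)Cl; n-butyllithium [Li]CCCC (lithium stays only in 33)
Why: Acylation of the lithium acetylide with a chloroformate introduces C17 cleanly.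

**Step 22**
Reactants: 34 ynoate
Product: 36 methyl (E)-5-(TBS-oxy)-3-(tributylstannyl)pent-2-enoate, via alkenylcopper adduct 35 (not isolated)
Conditions: Bu3SnH, LiN(iPr)2, THF, 0 °C; CuBr·SMe2, −78 °C; then 34 and MeOH (2 equiv), −78 °C; aq NH4Cl/NH3
Reagents that add atoms: tributyltin hydride CCCC[SnH](CCCC)CCCC; CuBr·SMe2 [Cu]Br.CSC (copper stays only in 35)
Why: Syn stannylcupration puts tin on the β-carbon C19 and copper on C18, and methanol present at −78 °C protonates the alkenylcopper with retention before it can equilibrate through the allenoate, so tin ends up trans to the ester and C17 ends up cis to C20.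

**Step 23**
Reactants: 36 stannyl enoate
Product: 37 (E)-5-(TBS-oxy)-3-(tributylstannyl)pent-2-en-1-ol
Conditions: iBu2AlH (2.5 equiv), CH2Cl2, −78 °C; aq potassium sodium tartrate
Reagents that add atoms: none
Why: 1,2-Reduction of the enoate leaves the alkenylstannane and its geometry untouched and gives a more electron-rich alkene for the halogenation.

**Step 24**
Reactants: 37 stannyl allylic alcohol
Product: 38 (E)-3-chloro-5-(TBS-oxy)pent-2-en-1-ol
Conditions: anhydrous CuCl2 (2.5 equiv), THF, 0 °C to rt
Reagents that add atoms: copper dichloride Cl[Cu]Cl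
Why: Chlorodestannylation with CuCl2 exchanges tin for chlorine at the same carbon with retention of alkene geometry, which leaves chlorine trans to C17.

**Step 25**
Reactants: 38 chloro allylic alcohol
Product: 39 (E)-3-chloro-5-(TBS-oxy)pent-2-enal
Conditions: activated MnO2, CH2Cl2, rt, dark; used at once
Reagents that add atoms: none
Why: Allylic oxidation with MnO2 is neutral and acid-free, which avoids E/Z equilibration of the β-chloroenal.

**Step 26**
Reactants: 30 tricyclic alkyne; 39 (E)-chloroenal
Product: 41 enynol (about 1:1 at C17), via methylzinc acetylide 40 (not isolated)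
Conditions: Me2Zn (3 equiv), toluene, rt, 2 h; then 39 (2 equiv), 0 °C to rt; H2O work-up
Reagents that add atoms: dimethylzinc C[Zn]C (zinc unit stays only in 40)
Why: In this zinc-mediated carbonyl alkynylation, Me2Zn metalates only the alkyne C–H and the zinc acetylide adds 1,2 to the enal without harming the enoate, the amine or the chloroalkene, and C17 is deliberately left uncontrolled because steps 27 and 28 reset it.

**Step 27**
Reactants: 41 enynol mixture
Product: 42 cross-conjugated enynone (C17 ketone)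
Conditions: activated MnO2, CH2Cl2, rt; filtered and used at once
Reagents that add atoms: none
Why: MnO2 oxidises the doubly activated (allylic and propargylic) alcohol under neutral, nucleophile-free conditions that keep the 18E geometry.

**Step 28**
Reactants: 42 enynone
Product: 43 (17S)-enynol (target arrangement at C17)
Conditions: (S)-2-methyl-CBS-oxazaborolidine (0.5 equiv), catecholborane (2 equiv), toluene, −78 °C; MeOH, then aq NaHCO3
Reagents that add atoms: none
Why: In this Corey–Bakshi–Shibata reduction, the linear alkynyl arm acts as the small group and the β,β-disubstituted chloroalkenyl arm as the large group, so the (S)-catalyst delivers hydride in the same sense as acetophenone to (R)-1-phenylethanol, giving the target arrangement, which is labelled 17S here only because alkynyl outranks alkenyl.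

**Step 29**
Reactants: 43 (17S)-enynol
Product: 44 (15Z,17R,18E)-dienol tert-butyl ester (14S)
Conditions: H2 (1 atm), Pd/CaCO3 poisoned with Pb(OAc)2, quinoline, EtOAc, rt; stopped after 1 equiv H2
Reagents that add atoms: none
Why: The Lindlar semihydrogenation delivers both hydrogens to one face of the alkyne to give the 15Z alkene, while the poisoned catalyst leaves the trisubstituted enoate and the chloroalkene alone and only the CIP letters at C14 and C17 change.

**Step 30**
Reactants: 44 dienol tert-butyl ester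
Product: 45 tris-TBS compound (C17 OTBS; C21 OTBS; C1 silyl ester)
Conditions: TBSOTf (4 equiv), 2,6-lutidine, CH2Cl2, 0 °C to rt; used crude
Reagents that add atoms: tert-butyldimethylsilyl triflate CC(C)(C)[Si](C)(C)OS(=O)(=O)C(F)(F)F
Why: The silyl triflate protects the bis-allylic alcohol and, by O-silylation of the ester carbonyl and loss of isobutene, converts the tert-butyl ester into a labile silyl ester without any protic acid that could ionise C17.

**Step 31**
Reactants: 45 tris-TBS compound
Product: 46 seco acid (C1 CO2H; C21 OH; C17 OTBS)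
Conditions: NH4F, MeOH/H2O, rt
Reagents that add atoms: none
Why: Mild fluoride cleaves the silyl ester and the unhindered primary silyl ether much faster than the hindered secondary ether at C17.

**Step 32**
Reactants: 46 seco acid
Product: 47 macrolactone 17-O-TBS ether
Conditions: EDCI·HCl, DMAP, DMAP·HCl, CHCl3/THF, reflux, syringe-pump addition (final 0.001 mol/L)
Reagents that add atoms: none
Why: The Keck macrolactonisation with its proton-transfer buffer suppresses N-acylurea formation, and the two ring-cis alkenes bend the chain so that the primary C21 hydroxyl can reach the activated C1.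

**Step 33**
Reactants: 47 macrolactone TBS ether
Product: 48 target CNP0129639.4
Conditions: HF·pyridine, pyridine, THF, rt
Reagents that add atoms: none
Why: Buffered fluoride desilylation frees the C17 hydroxyl without ionising the bis-allylic position or opening the lactone.

**Compound list**

| No. | Name | SMILES | Role |
|---|---|---|---|
| 1 | ethyl 2-(2-oxocyclopentyl)acetate (racemic) | CCOC(=O)CC1CCCC1=O | starting material |
| 2 | 2-(2-oxocyclopentyl)acetic acid (racemic) | OC(=O)CC1CCCC1=O | intermediate |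
| 3 | (R)-2-phenylglycinol | N[C@@H](CO)c1ccccc1 | starting material |
| 4 | tricyclic Meyers lactam: cis-fused cyclopenta[b]pyrrol-2-one with N and C9 bridged by O–CH2–CH(Ph); 9S,13R, phenyl carbon R | O=C1C[C@H]2CCC[C@]23OC[C@@H](c4ccccc4)N13 | intermediate |
| 5 | (3aR,6aS)-6a-allyl-1-[(R)-2-hydroxy-1-phenylethyl]hexahydrocyclopenta[b]pyrrol-2(1H)-one | O=C1C[C@H]2CCC[C@@]2(CC=C)N1[C@@H](CO)c1ccccc1 | intermediate |
| 6 | (3aR,6aS)-6a-allylhexahydrocyclopenta[b]pyrrol-2(1H)-one | O=C1C[C@H]2CCC[C@@]2(CC=C)N1 | intermediate |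
| 7 | tert-butyl (3aR,6aS)-6a-allyl-2-oxohexahydrocyclopenta[b]pyrrole-1(2H)-carboxylate | O=C1C[C@H]2CCC[C@@]2(CC=C)N1C(=O)OC(C)(C)C | intermediate |
| 8 | lithium enolate of 7 (not isolated) | [Li]OC1=C[C@H]2CCC[C@@]2(CC=C)N1C(=O)OC(C)(C)C | intermediate |
| 9 | tert-butyl (3R,3aR,6aS)-6a-allyl-3-methyl-2-oxohexahydrocyclopenta[b]pyrrole-1(2H)-carboxylate | O=C1[C@H](C)[C@H]2CCC[C@@]2(CC=C)N1C(=O)OC(C)(C)C | intermediate |
| 10 | (2R)-2-[(1R,2S)-2-allyl-2-(Boc-amino)cyclopentyl]propanoic acid | OC(=O)[C@H](C)[C@H]1CCC[C@@]1(CC=C)NC(=O)OC(C)(C)C | intermediate |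
| 11 | ethyl carbonic mixed anhydride of 10 (not isolated) | CCOC(=O)OC(=O)[C@H](C)[C@H]1CCC[C@@]1(CC=C)NC(=O)OC(C)(C)C | intermediate |
| 12 | tert-butyl N-{(1S,2R)-1-allyl-2-[(R)-1-hydroxypropan-2-yl]cyclopentyl}carbamate | OC[C@H](C)[C@H]1CCC[C@@]1(CC=C)NC(=O)OC(C)(C)C | intermediate |
| 13 | TBDPS ether of 12 | CC(C)(C)[Si](c1ccccc1)(c1ccccc1)OC[C@H](C)[C@H]1CCC[C@@]1(CC=C)NC(=O)OC(C)(C)C | intermediate |
| 14 | methyl propiolate | COC(=O)C#C | starting material |
| 15 | methyl (Z)-3-iodoacrylate | COC(=O)/C=C\I | intermediate |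
| 16 | B-alkyl-9-BBN from 13, boron on C6 (not isolated) | CC(C)(C)[Si](c1ccccc1)(c1ccccc1)OC[C@H](C)[C@H]1CCC[C@@]1(CCCB1C2CCCC1CCC2)NC(=O)OC(C)(C)C | intermediate |
| 17 | methyl (Z)-6-{(1S,2R)-1-(Boc-amino)-2-[(R)-1-(TBDPS-oxy)propan-2-yl]cyclopentyl}hex-2-enoate | CC(C)(C)[Si](c1ccccc1)(c1ccccc1)OC[C@H](C)[C@H]1CCC[C@@]1(CCC/C=C\C(=O)OC)NC(=O)OC(C)(C)C | intermediate |
| 18 | free amine of 17 (not isolated) | CC(C)(C)[Si](c1ccccc1)(c1ccccc1)OC[C@H](C)[C@H]1CCC[C@@]1(CCC/C=C\C(=O)OC)N | intermediate |
| 19 | methyl 2-{(1R,5S,7R)-1-[(R)-1-(TBDPS-oxy)propan-2-yl]-6-azaspiro[4.5]decan-7-yl}acetate | COC(=O)C[C@H]1CCC[C@]2(CCC[C@@H]2[C@@H](C)CO[Si](c2ccccc2)(c2ccccc2)C(C)(C)C)N1 | intermediate |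
| 20 | tert-butyl acetate | CC(=O)OC(C)(C)C | starting material |
| 21 | lithium enolate of tert-butyl acetate (not isolated) | [Li]OC(=C)OC(C)(C)C | intermediate |
| 22 | tert-butyl 4-(azaspirodecan-7-yl)-3-oxobutanoate, 5R,9S,13R,14R, C15 OTBDPS | CC(C)(C)OC(=O)CC(=O)C[C@H]1CCC[C@]2(CCC[C@@H]2[C@@H](C)CO[Si](c2ccccc2)(c2ccccc2)C(C)(C)C)N1 | intermediate |
| 23 | N-hydroxymethyl hemiaminal of 22 (not isolated) | CC(C)(C)OC(=O)CC(=O)C[C@H]1CCC[C@]2(CCC[C@@H]2[C@@H](C)CO[Si](c2ccccc2)(c2ccccc2)C(C)(C)C)N1CO | intermediate |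
| 24 | tricyclic β-keto ester (C3 ketone, C2 CO2tBu, C2 epimers/enol) | CC(C)(C)OC(=O)C1C(=O)C[C@H]2CCC[C@]3(CCC[C@@H]3[C@@H](C)CO[Si](c3ccccc3)(c3ccccc3)C(C)(C)C)N2C1 | intermediate |
| 25 | tricyclic β-hydroxy ester (mixture at C2, C3) | CC(C)(C)OC(=O)C1C(O)C[C@H]2CCC[C@]3(CCC[C@@H]3[C@@H](C)CO[Si](c3ccccc3)(c3ccccc3)C(C)(C)C)N2C1 | intermediate |
| 26 | C3 mesylate of 25 (not isolated) | CC(C)(C)OC(=O)C1C(OS(C)(=O)=O)C[C@H]2CCC[C@]3(CCC[C@@H]3[C@@H](C)CO[Si](c3ccccc3)(c3ccccc3)C(C)(C)C)N2C1 | intermediate |
| 27 | tricyclic tert-butyl enoate (C2=C3), C15 OTBDPS, 5R,9S,13R,14R | CC(C)(C)OC(=O)C1=CC[C@H]2CCC[C@]3(CCC[C@@H]3[C@@H](C)CO[Si](c3ccccc3)(c3ccccc3)C(C)(C)C)N2C1 | intermediate |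
| 28 | tricyclic enoate, C15 alcohol | CC(C)(C)OC(=O)C1=CC[C@H]2CCC[C@]3(CCC[C@@H]3[C@@H](C)CO)N2C1 | intermediate |
| 29 | tricyclic enoate, C15 aldehyde | CC(C)(C)OC(=O)C1=CC[C@H]2CCC[C@]3(CCC[C@@H]3[C@@H](C)C=O)N2C1 | intermediate |
| 30 | tricyclic enoate, C15≡C16 terminal alkyne | CC(C)(C)OC(=O)C1=CC[C@H]2CCC[C@]3(CCC[C@@H]3[C@@H](C)C#C)N2C1 | intermediate |
| 31 | 3-butyn-1-ol | OCCC#C | starting material |
| 32 | 4-(TBS-oxy)but-1-yne | C#CCCO[Si](C)(C)C(C)(C)C | intermediate |
| 33 | lithium acetylide of 32 (not isolated) | [Li]C#CCCO[Si](C)(C)C(C)(C)C | intermediate |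
| 34 | methyl 5-(TBS-oxy)pent-2-ynoate | COC(=O)C#CCCO[Si](C)(C)C(C)(C)C | intermediate |
| 35 | syn stannylcupration adduct, Cu on C18 cis to Sn on C19 (not isolated) | COC(=O)/C([Cu])=C(/[Sn](CCCC)(CCCC)CCCC)CCO[Si](C)(C)C(C)(C)C | intermediate |
| 36 | methyl (E)-5-(TBS-oxy)-3-(tributylstannyl)pent-2-enoate | COC(=O)/C=C(/[Sn](CCCC)(CCCC)CCCC)CCO[Si](C)(C)C(C)(C)C | intermediate |
| 37 | (E)-5-(TBS-oxy)-3-(tributylstannyl)pent-2-en-1-ol | OC/C=C(/[Sn](CCCC)(CCCC)CCCC)CCO[Si](C)(C)C(C)(C)C | intermediate |
| 38 | (E)-3-chloro-5-(TBS-oxy)pent-2-en-1-ol | OC/C=C(/Cl)CCO[Si](C)(C)C(C)(C)C | intermediate |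
| 39 | (E)-3-chloro-5-(TBS-oxy)pent-2-enal | O=C/C=C(/Cl)CCO[Si](C)(C)C(C)(C)C | intermediate |
| 40 | methylzinc acetylide of 30 (not isolated) | CC(C)(C)OC(=O)C1=CC[C@H]2CCC[C@]3(CCC[C@@H]3[C@@H](C)C#C[Zn]C)N2C1 | intermediate |
| 41 | enynol, both C17 epimers | CC(C)(C)OC(=O)C1=CC[C@H]2CCC[C@]3(CCC[C@@H]3[C@@H](C)C#CC(O)/C=C(/Cl)CCO[Si](C)(C)C(C)(C)C)N2C1 | intermediate |
| 42 | enynone (C17 ketone, 18E) | CC(C)(C)OC(=O)C1=CC[C@H]2CCC[C@]3(CCC[C@@H]3[C@@H](C)C#CC(=O)/C=C(/Cl)CCO[Si](C)(C)C(C)(C)C)N2C1 | intermediate |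
| 43 | (17S,18E)-enynol | CC(C)(C)OC(=O)C1=CC[C@H]2CCC[C@]3(CCC[C@@H]3[C@@H](C)C#C[C@@H](O)/C=C(/Cl)CCO[Si](C)(C)C(C)(C)C)N2C1 | intermediate |
| 44 | (14S,15Z,17R,18E)-dienol tert-butyl ester | CC(C)(C)OC(=O)C1=CC[C@H]2CCC[C@]3(CCC[C@@H]3[C@@H](C)/C=C\[C@@H](O)/C=C(/Cl)CCO[Si](C)(C)C(C)(C)C)N2C1 | intermediate |
| 45 | tris-TBS compound (TBS ester, 17-OTBS, 21-OTBS) | CC(C)(C)[Si](C)(C)OC(=O)C1=CC[C@H]2CCC[C@]3(CCC[C@@H]3[C@@H](C)/C=C\[C@@H](O[Si](C)(C)C(C)(C)C)/C=C(/Cl)CCO[Si](C)(C)C(C)(C)C)N2C1 | intermediate |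
| 46 | seco acid (17-OTBS, 21-OH) | OC(=O)C1=CC[C@H]2CCC[C@]3(CCC[C@@H]3[C@@H](C)/C=C\[C@@H](O[Si](C)(C)C(C)(C)C)/C=C(/Cl)CCO)N2C1 | intermediate |
| 47 | macrolactone 17-O-TBS ether | C[C@H]1/C=C\[C@@H](O[Si](C)(C)C(C)(C)C)/C=C(/Cl)CCOC(=O)C2=CC[C@H]3CCC[C@]4(CCC[C@H]14)N3C2 | intermediate |
| 48 | CNP0129639.4, (5R,9S,13R,14S,15Z,17R,18E) | C[C@H]1/C=C\[C@@H](O)/C=C(/Cl)CCOC(=O)C2=CC[C@H]3CCC[C@]4(CCC[C@H]14)N3C2 | target |

**Totals**
- Total step count: 33.
- Longest linear sequence: 26 steps (steps 1–9, 11–19 and 26–33).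

**Three steps most likely to fail**

Step 26: ligand-free zincation of a hindered alkyl alkyne may be slow, and methyl transfer to the enal may compete. The fallback replaces the acid–base generated zinc acetylide by a halide-derived chromium acetylide. It sets out from 30, which is iodinated at the alkyne terminus with I2 and morpholine (toluene, 45 °C) to give the 1-iodoalkyne F1. F1 is then coupled with 39 under Nozaki–Hiyama–Kishi conditions (CrCl2, 1 mol % NiCl2, THF, rt). These conditions tolerate the ester, the amine and the chloroalkene, and the fallback comes back to the route at 41.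

Step 28: the enynone 42 is an electrophilic β-chlorovinyl ketone that may lose its 18E geometry. The basic nitrogen or the branched alkyne terminus may also erode the selectivity of the oxazaborolidine reduction. The fallback avoids the ketone altogether. It sets out from 41, whose C17 epimers are separated by chromatography, and one of them is 43 itself. The other, the unwanted (17R)-enynol F2, is inverted by a Mitsunobu reaction with 4-nitrobenzoic acid (PPh3, DIAD, toluene, 0 °C) to the inverted 4-nitrobenzoate F3. Methanolysis of F3 (K2CO3, MeOH, 0 °C) comes back to the route at 43.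

Step 32: acyl activation of a zwitterionic, conjugated amino acid may give oligomers or N-acylurea for this untested ring geometry. The fallback activates the alcohol instead of the acid. It sets out from 46, which under Mitsunobu macrolactonisation conditions (PPh3, DIAD, toluene/THF, high dilution, 0 °C to rt) forms the C21 alkoxyphosphonium carboxylate F4. F4 closes by SN2 attack of the carboxylate at the achiral C21, and the fallback comes back to the route at 47.

**Further compounds**
F1 | step 26 | 1-iodoalkyne of 30 (iodine on C16) | CC(C)(C)OC(=O)C1=CC[C@H]2CCC[C@]3(CCC[C@@H]3[C@@H](C)C#CI)N2C1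
F2 | step 28 | (17R,18E)-enynol, C17 epimer of 43 | CC(C)(C)OC(=O)C1=CC[C@H]2CCC[C@]3(CCC[C@@H]3[C@@H](C)C#C[C@H](O)/C=C(/Cl)CCO[Si](C)(C)C(C)(C)C)N2C1
F3 | step 28 | 4-nitrobenzoate of 43 (C17 arrangement of the target) | CC(C)(C)OC(=O)C1=CC[C@H]2CCC[C@]3(CCC[C@@H]3[C@@H](C)C#C[C@@H](OC(=O)c3ccc(cc3)[N+](=O)[O-])/C=C(/Cl)CCO[Si](C)(C)C(C)(C)C)N2C1
F4 | step 32 | C21 alkoxytriphenylphosphonium carboxylate of 46 | [O-]C(=O)C1=CC[C@H]2CCC[C@]3(CCC[C@@H]3[C@@H](C)/C=C\[C@@H](O[Si](C)(C)C(C)(C)C)/C=C(/Cl)CCO[P+](c3ccccc3)(c3ccccc3)c3ccccc3)N2C1
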